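**Assumption:** cembrane locants are used throughout (C1 = ring CH bearing the α‑methylene carboxyl, C3 = carbinol, C11 = CHOAc, C12 = lactone C–O carbon). The target SMILES reads as (1R,3S,4E,7E,11S,12R), with a seven‑membered α‑methylene lactone bridging C1 and C12 on a 14‑membered carbocycle. The route is a paper design; nothing here has been run.

## Retrosynthetic overview

1. C3 carbinol ⇐ (R)‑CBS reduction of the macrocyclic enone ⇐ Nozaki–Hiyama–Kishi macrocyclisation (C3–C4); the 14‑membered ring closes last.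
2. Seco chain ⇐ B‑alkyl Suzuki (C8–C9) of a vinyl‑bearing acetoxy ε‑lactone with the symmetric linchpin (2E,5E)‑2,6‑diiodohepta‑2,5‑diene, which supplies C4–C8 and both E‑trisubstituted alkenes.
3. Acetoxy ε‑lactone (7‑membered ring, closed first) ⇐ new acetate‑relay epoxide‑opening/lactonisation of an (11R,12R)‑vinyl epoxide active ester (inverts C11, retains C12, installs the OAc).
4. Vinyl epoxide ⇐ HWE, Sharpless epoxidation (D‑DET) and Wittig on a methyl ketone; acrylate ⇐ SeO2 oxidation of the isopropenyl group.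
5. C1 stereocentre and ten carbons (C12–C14, C1–C3, C15–C17, C12‑Me) ⇐ (R)‑limonene by ring ozonolysis.

## Route

**Step 1**
Reactants: 1, (R)‑(+)‑limonene
Product: 2, (5R)‑7,7‑dimethoxy‑5‑(prop‑1‑en‑2‑yl)heptan‑2‑one
Conditions: O3 (1 equiv), CH2Cl2–MeOH, −78 °C; Me2S; then p‑TsOH (cat.), MeOH, rt
Reagents that add atoms: ozone, [O-][O+]=O; methanol, CO
Why: Ozonolysis is selective for the electron‑rich trisubstituted ring alkene over the isopropenyl group, and only the aldehyde is acetalised under mild acid; limonene C4 becomes C1 (R) untouched.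

**Step 2**
Reactants: 2
Product: 3, (5R)‑5‑(3‑hydroxyprop‑1‑en‑2‑yl)‑7,7‑dimethoxyheptan‑2‑one
Conditions: SeO2 (0.5 equiv), t‑BuOOH, CH2Cl2, rt (recycle recovered 2)
Reagents that add atoms: selenium dioxide, O=[Se]=O (O donor; reoxidised by TBHP, CC(C)(C)OO)
Why: SeO2/TBHP allylic oxidation (ene then [2,3] shift) of a 1,1‑disubstituted alkene occurs at the allylic CH3 in preference to the allylic CH, giving the 2‑substituted allyl alcohol (future C17).

**Step 3**
Reactants: 3
Product: 4, (5R)‑5‑[3‑(tert‑butyldiphenylsilyloxy)prop‑1‑en‑2‑yl]‑7,7‑dimethoxyheptan‑2‑one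
Conditions: TBDPSCl, imidazole, DMF, rt
Reagents that add atoms: TBDPSCl, CC(C)(C)[Si](Cl)(c1ccccc1)c1ccccc1
Why: Routine silylation of the primary alcohol, so that only one allylic alcohol is present at the epoxidation stage.

**Step 4**
Reactants: 4
Product: 5, ethyl (2E,6R)‑6‑[3‑(TBDPS‑oxy)prop‑1‑en‑2‑yl]‑8,8‑dimethoxy‑3‑methyloct‑2‑enoate
Conditions: (EtO)2P(O)CH2CO2Et, NaH, THF, 0 → 50 °C (E:Z about 5:1 expected)
Reagents that add atoms: triethyl phosphonoacetate, CCOC(=O)CP(=O)(OCC)OCC
Why: Horner–Wadsworth–Emmons olefination of the methyl ketone adds C11 and C10 and favours the E‑enoate with the ester trans to the larger chain.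

**Step 5**
Reactants: 5
Product: 6, (2E,6R)‑6‑[3‑(TBDPS‑oxy)prop‑1‑en‑2‑yl]‑8,8‑dimethoxy‑3‑methyloct‑2‑en‑1‑ol
Conditions: DIBAL‑H, CH2Cl2, −78 °C; chromatographic removal of the minor Z isomer
Reagents that add atoms: none
Why: DIBAL 1,2‑reduction of the enoate gives the geraniol‑type E‑allylic alcohol; acetal and silyl ether are inert.

**Step 6**
Reactants: 6
Product: 7, [(2R,3R)‑3‑{(3R)‑3‑[3‑(TBDPS‑oxy)prop‑1‑en‑2‑yl]‑5,5‑dimethoxypentyl}‑3‑methyloxiran‑2‑yl]methanol
Conditions: Ti(OiPr)4 (10 mol %), D‑(−)‑DET (12 mol %), t‑BuOOH, 4 Å MS, CH2Cl2, −20 °C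
Reagents that add atoms: tert‑butyl hydroperoxide, CC(C)(C)OO
Why: Sharpless asymmetric epoxidation under reagent control; D‑(−)‑DET gives the (2R,3R) epoxy alcohol (mirror of the L‑(+)‑DET/geraniol (2S,3S) outcome), setting C12 (R, final) and C11 (R, inverted in step 13).

**Step 7**
Reactants: 7
Product: 8, 2‑{(3R)‑1‑[(2R,3R)‑3‑(hydroxymethyl)‑2‑methyloxiran‑2‑yl]‑5,5‑dimethoxypentan‑3‑yl}prop‑2‑en‑1‑ol
Conditions: TBAF, AcOH (buffer), THF, 0 °C → rt
Reagents that add atoms: none
Why: Fluoride desilylation; buffering suppresses Payne rearrangement of the epoxy alcohol.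

**Step 8**
Reactants: 8
Product: 9, (3R)‑3‑(2,2‑dimethoxyethyl)‑5‑[(2R,3R)‑3‑(hydroxymethyl)‑2‑methyloxiran‑2‑yl]‑2‑methylidenepentanal
Conditions: MnO2, CH2Cl2, rt
Reagents that add atoms: none
Why: MnO2 oxidises only the allylic alcohol; the non‑allylic epoxy alcohol is untouched.

**Step 9**
Reactants: 9
Product: 10, (3R)‑3‑(2,2‑dimethoxyethyl)‑5‑[(2R,3R)‑3‑(hydroxymethyl)‑2‑methyloxiran‑2‑yl]‑2‑methylidenepentanoic acid
Conditions: NaClO2, NaH2PO4/Na2HPO4 (pH about 6), 2‑methyl‑2‑butene, t‑BuOH–H2O, 0 °C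
Reagents that add atoms: sodium chlorite, [Na+].[O-]Cl=O
Why: Pinnick oxidation of the 2‑substituted acrolein to the acrylic acid, done at the robust epoxy‑alcohol stage before the acid‑labile vinyl epoxide exists.

**Step 10**
Reactants: 10
Product: 11, (3R)‑3‑(2,2‑dimethoxyethyl)‑5‑[(2R,3S)‑3‑formyl‑2‑methyloxiran‑2‑yl]‑2‑methylidenepentanoic acid (descriptor change at C11 is CIP only)
Conditions: Dess–Martin periodinane, NaHCO3, CH2Cl2, 0 °C; used crude
Reagents that add atoms: none
Why: Dess–Martin oxidation of the epoxy alcohol to the epoxy aldehyde is mild and tolerates the free acid and the epoxide.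

**Step 11**
Reactants: 11
Product: 12, (3R)‑3‑(2,2‑dimethoxyethyl)‑2‑methylidene‑5‑[(2R,3R)‑2‑methyl‑3‑vinyloxiran‑2‑yl]pentanoic acid (handled as its Et3NH+ salt)
Conditions: Ph3PCH3Br (3.5 equiv), KHMDS (3.3 equiv), THF, −78 → 0 °C; pH 6–7 work‑up
Reagents that add atoms: methyltriphenylphosphonium bromide, C[P+](c1ccccc1)(c1ccccc1)c1ccccc1.[Br-]
Why: Wittig methylenation adds C9; the first equivalent of ylide forms the carboxylate, which deactivates the acrylate toward conjugate addition.

**Step 12**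
Reactants: 12
Product: 13, pentafluorophenyl (3R)‑3‑(2,2‑dimethoxyethyl)‑2‑methylidene‑5‑[(2R,3R)‑2‑methyl‑3‑vinyloxiran‑2‑yl]pentanoate
Conditions: C6F5OH, EDC·HCl, DMAP (cat.), CH2Cl2, 0 °C
Reagents that add atoms: pentafluorophenol, Oc1c(F)c(F)c(F)c(F)c1F
Why: Carbodiimide esterification under near‑neutral conditions gives an isolable active ester that serves as the internal acyl donor.

**Step 13 (new transformation)**
Reactants: 13
Product: 14, (4R,7R)‑7‑[(1S)‑1‑acetoxyprop‑2‑en‑1‑yl]‑4‑(2,2‑dimethoxyethyl)‑7‑methyl‑3‑methylideneoxepan‑2‑one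
Conditions: n‑Bu4NOAc (1.5 equiv), (salen)Co(III)OAc (5 mol %), 4 Å MS, THF–toluene (0.01 M), 23 → 40 °C
Reagents that add atoms: tetrabutylammonium acetate, CC(=O)[O-].CCCC[N+](CCCC)(CCCC)CCCC
Why: Proposed new method: acetate‑relay epoxide‑opening/acyl‑transfer lactonisation — Co(III)‑delivered acetate opens the activated vinyl epoxide by SN2 at the allylic secondary carbon C11 (C12 is fully substituted), inverting C11 (R→S); the C12 tertiary alkoxide, formed with retention, closes the ε‑lactone on the tethered C6F5 ester (7‑membered acyl substitution), expelling weakly nucleophilic C6F5O−; the net result is stereospecific anti addition giving (11S,12R) with acetate and lactone in their final positions and no acylation of a free tertiary alcohol; closest known reaction types are (salen)Co/Cr‑ or onium‑carboxylate ring opening of epoxides, the epoxide/anhydride (or epoxide/aryl ester) insertion step of ring‑opening copolymerisation, and nucleophile‑triggered epoxide‑opening/γ‑lactonisation of epoxy esters.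

**Step 14**
Reactants: 15, 1‑bromobut‑2‑yne; 16, prop‑1‑ynylmagnesium bromide
Product: 17, hepta‑2,5‑diyne
Conditions: CuCl (5 mol %), THF, 0 °C → reflux
Reagents that add atoms: none (both partners are listed reactants)
Why: Copper‑catalysed propargylic substitution of the bromide by the alkynyl Grignard gives the skipped diyne.

**Step 15**
Reactants: 17
Product: 18, (2E,5E)‑2,6‑diiodohepta‑2,5‑diene
Conditions: Cp2Zr(H)Cl (5 equiv), THF, 50 °C; then I2, 0 °C
Reagents that add atoms: iodine, II
Why: Syn hydrozirconation under equilibrating conditions places Zr on the methyl‑bearing carbon of each 2‑alkyne, and iodinolysis with retention gives the (E,E)‑bis(2‑iodoalkene).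

**Step 16**
Reactants: 14; 18 (3 equiv, excess recovered)
Product: 19, (4R,7R)‑7‑[(1S,4E,7E)‑1‑acetoxy‑8‑iodo‑4‑methylnona‑4,7‑dien‑1‑yl]‑4‑(2,2‑dimethoxyethyl)‑7‑methyl‑3‑methylideneoxepan‑2‑one
Conditions: 9‑BBN (1.3 equiv), THF, 0 °C → rt; then 18, Pd(dppf)Cl2 (10 mol %), AsPh3, Cs2CO3, DMF–H2O, rt
Reagents that add atoms: none
Why: 9‑BBN hydroborates the monosubstituted vinyl group at C9 in preference to the electron‑poor exo‑methylene, and B‑alkyl Suzuki–Miyaura coupling forms C8–C9 with retention of the E‑iodide geometry; excess symmetric diiodide enforces mono‑coupling.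

**Step 17**
Reactants: 19
Product: 20, 2‑{(4R,7R)‑7‑[(1S,4E,7E)‑1‑acetoxy‑8‑iodo‑4‑methylnona‑4,7‑dien‑1‑yl]‑7‑methyl‑3‑methylidene‑2‑oxooxepan‑4‑yl}acetaldehyde
Conditions: PPTS, acetone–H2O (10:1), 45 °C
Reagents that add atoms: water, O
Why: Mild acid hydrolysis of the dimethyl acetal; lactone, acetate, vinyl iodide and skipped diene tolerate PPTS.

**Step 18**
Reactants: 20
Product: 21, (1R,4E,7E,11S,12R)‑11‑acetoxy‑3‑hydroxy cembranolide macrocycle as a C3‑epimer mixture
Conditions: CrCl2 (10 equiv), NiCl2 (10 mol %), DMSO–THF, 2 mM (syringe pump), rt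
Reagents that add atoms: none
Why: Nozaki–Hiyama–Kishi macrocyclisation adds the alkenyl‑Cr species (retention of E geometry) chemoselectively to the aldehyde, tolerating lactone, acetate and acrylate; it closes the 14‑membered ring at C3–C4, and C3 selectivity is not needed here.

**Step 19**
Reactants: 21
Product: 22, macrocyclic C3 enone
Conditions: Dess–Martin periodinane, NaHCO3, CH2Cl2, 0 °C
Reagents that add atoms: none
Why: Dess–Martin oxidation converges both C3 epimers on one α‑methyl enone without touching the skipped diene.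

**Step 20**
Reactants: 22
Product: 23, target
Conditions: (R)‑2‑methyl‑CBS‑oxazaborolidine, catecholborane, toluene–CH2Cl2, −78 °C
Reagents that add atoms: none
Why: Corey–Bakshi–Shibata reduction under catalyst control; with the α‑methylalkenyl group as the large substituent and C2H2 as the small one, the (R)‑catalyst gives the (3S)‑allylic alcohol, and catecholborane at −78 °C leaves the lactone, acetate and exo‑methylene alone.

## Compound list

1 | (R)‑(+)‑limonene | CC1=CC[C@@H](CC1)C(C)=C | starting material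
2 | (5R)‑7,7‑dimethoxy‑5‑(prop‑1‑en‑2‑yl)heptan‑2‑one | CC(=O)CC[C@H](CC(OC)OC)C(C)=C | intermediate
3 | (5R)‑5‑(3‑hydroxyprop‑1‑en‑2‑yl)‑7,7‑dimethoxyheptan‑2‑one | CC(=O)CC[C@H](CC(OC)OC)C(=C)CO | intermediate
4 | TBDPS ether of 3 | CC(=O)CC[C@H](CC(OC)OC)C(=C)CO[Si](c1ccccc1)(c1ccccc1)C(C)(C)C | intermediate
5 | ethyl (2E,6R)‑enoate | CCOC(=O)/C=C(\C)CC[C@H](CC(OC)OC)C(=C)CO[Si](c1ccccc1)(c1ccccc1)C(C)(C)C | intermediate
6 | (2E,6R)‑allylic alcohol | OC/C=C(\C)CC[C@H](CC(OC)OC)C(=C)CO[Si](c1ccccc1)(c1ccccc1)C(C)(C)C | intermediate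
7 | (11R,12R)‑epoxy alcohol, TBDPS ether | OC[C@H]1O[C@]1(C)CC[C@H](CC(OC)OC)C(=C)CO[Si](c1ccccc1)(c1ccccc1)C(C)(C)C | intermediate
8 | epoxy diol | OC[C@H]1O[C@]1(C)CC[C@H](CC(OC)OC)C(=C)CO | intermediate
9 | epoxy‑alcohol enal | OC[C@H]1O[C@]1(C)CC[C@H](CC(OC)OC)C(=C)C=O | intermediate
10 | epoxy‑alcohol acrylic acid | OC[C@H]1O[C@]1(C)CC[C@H](CC(OC)OC)C(=C)C(=O)O | intermediate
11 | epoxy‑aldehyde acrylic acid | O=C[C@H]1O[C@]1(C)CC[C@H](CC(OC)OC)C(=C)C(=O)O | intermediate
12 | (11R,12R)‑vinyl‑epoxide acrylic acid | C=C[C@H]1O[C@]1(C)CC[C@H](CC(OC)OC)C(=C)C(=O)O | intermediate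
13 | pentafluorophenyl ester of 12 | C=C[C@H]1O[C@]1(C)CC[C@H](CC(OC)OC)C(=C)C(=O)Oc1c(F)c(F)c(F)c(F)c1F | intermediate
14 | (4R,7R)‑7‑[(1S)‑1‑acetoxyallyl]‑4‑(2,2‑dimethoxyethyl)‑7‑methyl‑3‑methylideneoxepan‑2‑one | C=C1C(=O)O[C@](C)(CC[C@@H]1CC(OC)OC)[C@@H](OC(C)=O)C=C | intermediate
15 | 1‑bromobut‑2‑yne | CC#CCBr | starting material
16 | prop‑1‑ynylmagnesium bromide | CC#C[Mg]Br | starting material
17 | hepta‑2,5‑diyne | CC#CCC#CC | intermediate
18 | (2E,5E)‑2,6‑diiodohepta‑2,5‑diene | C/C(I)=C\C/C=C(\C)I | intermediate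
19 | iodo‑diene lactone acetal | C=C1C(=O)O[C@](C)(CC[C@@H]1CC(OC)OC)[C@@H](OC(C)=O)CC/C(C)=C/C/C=C(\C)I | intermediate
20 | iodo‑diene lactone aldehyde | C=C1C(=O)O[C@](C)(CC[C@@H]1CC=O)[C@@H](OC(C)=O)CC/C(C)=C/C/C=C(\C)I | intermediate
21 | macrocyclic allylic alcohol, C3 epimers | C=C1C(=O)O[C@]2(C)CC[C@@H]1CC(O)/C(C)=C/C/C=C(\C)CC[C@@H]2OC(C)=O | intermediate
22 | macrocyclic C3 enone | C=C1C(=O)O[C@]2(C)CC[C@@H]1CC(=O)/C(C)=C/C/C=C(\C)CC[C@@H]2OC(C)=O | intermediate
23 | target | C=C1C(=O)O[C@]2(C)CC[C@@H]1C[C@H](O)/C(C)=C/C/C=C(\C)CC[C@@H]2OC(C)=O | target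

## Summary

Total steps: 20. Longest linear sequence: 18 (steps 1–13, then 16–20).

**Steps most likely to fail, with fallbacks**

1. **Step 13 (new acetate‑relay lactonisation).** Risks are 1,2‑acetyl migration followed by eight‑membered lactone closure, SN2′ opening at C9, or sluggish opening of the trisubstituted epoxide. Fallback with known chemistry: run step 6 with L‑(+)‑DET to get the (11S,12S) series. On the epoxy‑alcohol acid (diastereomer of 10), Ti(OiPr)4‑mediated C3‑selective intramolecular opening of the 2,3‑epoxy alcohol by the carboxylic acid attacks C12 with inversion and gives the hydroxy ε‑lactone 10,11‑diol. Then silylate the primary OH, acetylate C11‑OH, desilylate, oxidise, and methylenate (Zn/CH2Br2/TiCl4, non‑basic) to reach 14.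

2. **Step 16 (hydroboration/B‑alkyl Suzuki).** Risks are borane attack on the α‑methylene lactone, base‑induced lactone or acetate damage, and double coupling. Fallback: mask the exo‑methylene as its PhSH conjugate adduct before hydroboration, carry the sulfide through steps 16–20, and regenerate the alkene at the end by NaIO4 oxidation and sulfoxide syn‑elimination.

3. **Step 18 (NHK macrocyclisation).** Risks are oligomerisation, slow activation of the hindered trisubstituted iodide, and E/Z erosion. Fallback: reverse the order of the two couplings. Hydrolyse the acetal of 14, run an intermolecular NHK with excess 18, then DMP and (R)‑CBS on the acyclic enone, and close the ring by intramolecular B‑alkyl Suzuki–Miyaura coupling (C8–C9) at high dilution.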